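**Retrosynthetic overview**

- The plan rests on ring A: C4a (bonded to the C4 carbonyl) and C8 (bearing the prenyl group) are the two carbons ortho to C8a–O1. In the open aryl ether they are the two equivalent ortho positions of a symmetric 2,6-dibromo-3,5-bis(MOM-oxy)phenyl ring.
- C8–prenyl is disconnected last (Stille coupling on the 8-bromoflavanone, then MOM removal).
- Ring C is closed at C4–C4a by bromine–lithium exchange and attack of the aryllithium on a tethered Weinreb amide; one bromine is spent, the other is left at C8.
- O1–C2 and the C2 stereocentre come from Mitsunobu inversion of an (R)-homoallylic benzylic alcohol by the dibromophenol; the allyl group is then cut down to the C3–C4 acid and amide.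
- Ring order: ring A is bought as 4,6-dibromoresorcinol and hydroxylated between the bromines; the pyran ring of the ring B chroman is made first; ring C is closed last.

Key step: step 9

Assumption: the facial sense of the phosphoric acid catalyst in step 4 is taken from simple aryl aldehydes; the configuration of the carbinol would be confirmed (Mosher esters) before step 5 and the antipodal catalyst used if it proved opposite.

**Step 1**
Reactants: 1 4,6-dibromobenzene-1,3-diol (4,6-dibromoresorcinol)
Product: 2 1,5-dibromo-2,4-bis(methoxymethoxy)benzene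
Conditions: MOMCl, i-Pr2NEt, CH2Cl2, 0 °C → rt
Reagents that add atoms: chloromethyl methyl ether, COCCl
Why: O-alkylation of both acidic ortho-bromophenols by the reactive chloromethyl ether (MOM protection) should be clean, and MOM ethers tolerate LiN(i-Pr)2 and n-BuLi and later chelate the aryllithium of the key step.

**Step 2**
Reactants: 2 1,5-dibromo-2,4-bis(methoxymethoxy)benzene
Product: 5 2,6-dibromo-3,5-bis(methoxymethoxy)phenol, via aryllithium 3 (not isolated), via lithium aryltrimethoxyborate 4 (not isolated)
Conditions: LiN(i-Pr)2, THF, −78 °C; B(OMe)3, −78 → 0 °C; AcOH, 30% H2O2, 0 °C → rt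
Reagents that add atoms: hydrogen peroxide, OO
Why: Deprotonative lithiation by the amide base (no halogen–metal exchange) should take the most acidic ring hydrogen, the one flanked by both bromines, and borylation followed by boronate oxidation (1,2-aryl shift to oxygen) places the hydroxyl between the bromines without any regiochemical choice in a bromination.

**Step 3**
Reactants: 6 4-hydroxybenzaldehyde; 7 isoprene
Product: 8 2,2-dimethylchroman-6-carbaldehyde
Conditions: 85% H3PO4, xylene, 30–35 °C
Reagents that add atoms: none
Why: Acid-catalysed chroman annulation of a phenol with isoprene (Friedel–Crafts prenylation ortho to OH, then Markovnikov hydroalkoxylation of the trisubstituted alkene) can only occur at the two equivalent positions ortho to OH because the para position carries the formyl group.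

**Step 4**
Reactants: 8 2,2-dimethylchroman-6-carbaldehyde
Product: 10 (R)-1-(2,2-dimethylchroman-6-yl)but-3-en-1-ol, via pinacol borate ester 9 (not isolated)
Conditions: allylB(pin), (R)-TRIP phosphoric acid [(R)-3,3'-bis(2,4,6-triisopropylphenyl)-1,1'-binaphthyl-2,2'-diyl hydrogen phosphate] (5 mol%), toluene, −30 °C; aq NaHCO3
Reagents that add atoms: allylboronic acid pinacol ester, C=CCB1OC(C)(C)C(C)(C)O1
Why: Chiral Brønsted acid-catalysed allylboration of an aryl aldehyde proceeds through a closed chair transition state in which the (R)-phosphoric acid, hydrogen-bonded to the boronate oxygen and the formyl hydrogen, should direct allyl transfer to the Re face and so set the (R)-carbinol centre.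

**Step 5**
Reactants: 5 2,6-dibromo-3,5-bis(methoxymethoxy)phenol; 10 (R)-1-(2,2-dimethylchroman-6-yl)but-3-en-1-ol
Product: 11 (S)-6-{1-[2,6-dibromo-3,5-bis(methoxymethoxy)phenoxy]but-3-en-1-yl}-2,2-dimethylchroman
Conditions: PPh3, DIAD, toluene, −20 °C → rt
Reagents that add atoms: none
Why: Mitsunobu etherification should form the O1–C2 bond by SN2 attack of the phenoxide on the alkoxyphosphonium ion with inversion, turning the (R)-carbinol into the (S)-ether (future C2); the two ortho bromines make the phenol acidic enough for fast proton transfer, and a non-polar solvent at low temperature holds back ionisation of the electron-rich benzylic centre.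

**Step 6**
Reactants: 11 (S)-6-{1-[2,6-dibromo-3,5-bis(methoxymethoxy)phenoxy]but-3-en-1-yl}-2,2-dimethylchroman
Product: 13 (S)-3-[2,6-dibromo-3,5-bis(methoxymethoxy)phenoxy]-3-(2,2-dimethylchroman-6-yl)propanal, via 1,2-diol 12 (not isolated)
Conditions: OsO4 (cat.), NaIO4, 2,6-lutidine, dioxane/H2O, rt
Reagents that add atoms: sodium periodate NaIO4, [Na+].[O-]I(=O)(=O)=O (oxygen delivered through OsO4)
Why: Lemieux–Johnson cleavage (dihydroxylation, then periodate glycol cleavage) acts on the only alkene present, and the lutidine-buffered medium should spare the MOM ethers and keep the β-aryloxy aldehyde from eliminating, with the stereocentre untouched.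

**Step 7**
Reactants: 13 (S)-3-[2,6-dibromo-3,5-bis(methoxymethoxy)phenoxy]-3-(2,2-dimethylchroman-6-yl)propanal
Product: 14 (S)-3-[2,6-dibromo-3,5-bis(methoxymethoxy)phenoxy]-3-(2,2-dimethylchroman-6-yl)propanoic acid
Conditions: NaClO2, NaH2PO4, 2-methyl-2-butene, t-BuOH/H2O, 0 °C → rt
Reagents that add atoms: sodium chlorite NaClO2, [Na+].[O-]Cl=O
Why: Pinnick oxidation converts the aldehyde to the acid in a weakly acidic buffer without enolisation, so the aryloxide at the β-carbon is not expelled, while 2-methyl-2-butene traps hypochlorous acid before it can chlorinate the electron-rich rings.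

**Step 8**
Reactants: 14 (S)-3-[2,6-dibromo-3,5-bis(methoxymethoxy)phenoxy]-3-(2,2-dimethylchroman-6-yl)propanoic acid
Product: 15 (S)-3-[2,6-dibromo-3,5-bis(methoxymethoxy)phenoxy]-3-(2,2-dimethylchroman-6-yl)-N-methoxy-N-methylpropanamide
Conditions: MeNH(OMe)·HCl, EDC·HCl, HOBt, N-methylmorpholine, CH2Cl2, 0 °C → rt
Reagents that add atoms: N,O-dimethylhydroxylamine hydrochloride, CNOC.Cl
Why: Carbodiimide-mediated amide coupling through the hydroxybenzotriazole ester needs only a weak amine base at 0 °C, which should avoid E1cB loss of the aryloxide from the activated acid.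

**Step 9**
Reactants: 15 (S)-3-[2,6-dibromo-3,5-bis(methoxymethoxy)phenoxy]-3-(2,2-dimethylchroman-6-yl)-N-methoxy-N-methylpropanamide
Product: 18 (S)-8-bromo-2-(2,2-dimethylchroman-6-yl)-5,7-bis(methoxymethoxy)chroman-4-one, via aryllithium 16 (not isolated), via lithium hemiaminal alkoxide 17 (not isolated)
Conditions: n-BuLi (1.05 equiv), THF (high dilution), −100 °C; AcOH/THF, −100 → −78 °C
Reagents that add atoms: none
Why: n-BuLi should exchange one of the two equivalent bromines that flank the ether oxygen (each also ortho to an OMOM group, which speeds the exchange and chelates lithium), and aryllithium 16 adds to the tethered N-methoxy-N-methylamide carbonyl to give the chelated tetrahedral intermediate 17, which collapses to ketone 18 only on the acidic quench; this is a Parham cyclisation with a Weinreb amide as internal electrophile, closest to the known closure of 3-(2-bromoaryloxy)propanoic acid derivatives to chroman-4-ones. Ring C closes in a 6-exo-trig mode by forming the C4–C4a bond. No stereocentre is formed: C2 is carried in from step 5 and the hemiaminal carbon of 17 is lost on collapse. The step needs chemoselectivity for bromine–lithium exchange over addition of n-BuLi to the amide and over α-deprotonation (which would expel the aryloxide from C2); this rests on the high exchange rate of a bromide between two oxygen substituents, on one equivalent of base at −100 °C, and on the fast intramolecular trap. No regioselectivity is needed, because the aryl ring is symmetric about its C1–C4 axis and either exchange leaves the other bromine at C8. Because the carbonyl stays masked in 17 until the cold acetic acid quench, the flavanone never meets base and cannot racemise by ring-opening to the chalcone.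

**Step 10**
Reactants: 18 (S)-8-bromo-2-(2,2-dimethylchroman-6-yl)-5,7-bis(methoxymethoxy)chroman-4-one
Product: 19 (S)-2-(2,2-dimethylchroman-6-yl)-5,7-bis(methoxymethoxy)-8-(3-methylbut-2-en-1-yl)chroman-4-one
Conditions: tributyl(3-methylbut-2-en-1-yl)stannane, Pd(PPh3)4 (10 mol%), DMF, 100 °C
Reagents that add atoms: tributyl(3-methylbut-2-en-1-yl)stannane, CC(C)=CC[Sn](CCCC)(CCCC)CCCC
Why: Stille coupling (oxidative addition of zerovalent palladium into C8–Br, transmetalation from the allylic stannane, reductive elimination from the less hindered primary prenyl terminus) should give the linear prenyl group, and its neutral conditions leave the base-sensitive flavanone closed so that C2 stays (S).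

**Step 11**
Reactants: 19 (S)-2-(2,2-dimethylchroman-6-yl)-5,7-bis(methoxymethoxy)-8-(3-methylbut-2-en-1-yl)chroman-4-one
Product: 20 euchrenone a16, (S)-2-(2,2-dimethylchroman-6-yl)-5,7-dihydroxy-8-(3-methylbut-2-en-1-yl)chroman-4-one
Conditions: 3 M aq HCl, MeOH, 40 °C
Reagents that add atoms: none
Why: Acid-catalysed cleavage of the two aryl MOM acetals (transfer of the methoxymethyl group to methanol) is a standard last step for prenylated flavanones and, kept mild and short, should not cyclise the prenyl group onto the 7-hydroxyl or open ring C.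

**Compound list**

1 | 4,6-dibromobenzene-1,3-diol (4,6-dibromoresorcinol) | Oc1cc(O)c(Br)cc1Br | starting material
2 | 1,5-dibromo-2,4-bis(methoxymethoxy)benzene | COCOc1cc(OCOC)c(Br)cc1Br | intermediate
3 | 2,6-dibromo-3,5-bis(methoxymethoxy)phenyllithium | [Li]c1c(Br)c(OCOC)cc(OCOC)c1Br | intermediate
4 | lithium [2,6-dibromo-3,5-bis(methoxymethoxy)phenyl]trimethoxyborate | [Li+].CO[B-](OC)(OC)c1c(Br)c(OCOC)cc(OCOC)c1Br | intermediate
5 | 2,6-dibromo-3,5-bis(methoxymethoxy)phenol | COCOc1cc(OCOC)c(Br)c(O)c1Br | intermediate
6 | 4-hydroxybenzaldehyde | O=Cc1ccc(O)cc1 | starting material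
7 | isoprene | C=CC(C)=C | starting material
8 | 2,2-dimethylchroman-6-carbaldehyde | O=Cc1ccc2c(c1)CCC(C)(C)O2 | intermediate
9 | 2-{[(1R)-1-(2,2-dimethylchroman-6-yl)but-3-en-1-yl]oxy}-4,4,5,5-tetramethyl-1,3,2-dioxaborolane | C=CC[C@@H](OB1OC(C)(C)C(C)(C)O1)c1ccc2c(c1)CCC(C)(C)O2 | intermediate
10 | (R)-1-(2,2-dimethylchroman-6-yl)but-3-en-1-ol | C=CC[C@@H](O)c1ccc2c(c1)CCC(C)(C)O2 | intermediate
11 | (S)-6-{1-[2,6-dibromo-3,5-bis(methoxymethoxy)phenoxy]but-3-en-1-yl}-2,2-dimethylchroman | C=CC[C@H](Oc1c(Br)c(OCOC)cc(OCOC)c1Br)c1ccc2c(c1)CCC(C)(C)O2 | intermediate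
12 | (4S)-4-[2,6-dibromo-3,5-bis(methoxymethoxy)phenoxy]-4-(2,2-dimethylchroman-6-yl)butane-1,2-diol (both C2 epimers) | OCC(O)C[C@H](Oc1c(Br)c(OCOC)cc(OCOC)c1Br)c1ccc2c(c1)CCC(C)(C)O2 | intermediate
13 | (S)-3-[2,6-dibromo-3,5-bis(methoxymethoxy)phenoxy]-3-(2,2-dimethylchroman-6-yl)propanal | O=CC[C@H](Oc1c(Br)c(OCOC)cc(OCOC)c1Br)c1ccc2c(c1)CCC(C)(C)O2 | intermediate
14 | (S)-3-[2,6-dibromo-3,5-bis(methoxymethoxy)phenoxy]-3-(2,2-dimethylchroman-6-yl)propanoic acid | OC(=O)C[C@H](Oc1c(Br)c(OCOC)cc(OCOC)c1Br)c1ccc2c(c1)CCC(C)(C)O2 | intermediate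
15 | (S)-3-[2,6-dibromo-3,5-bis(methoxymethoxy)phenoxy]-3-(2,2-dimethylchroman-6-yl)-N-methoxy-N-methylpropanamide | Brc1c(OCOC)cc(OCOC)c(Br)c1O[C@H](c1ccc2c(c1)CCC(C)(C)O2)CC(=O)N(C)OC | intermediate
16 | aryllithium from 15 (lithium in place of one bromine) | [Li]c1c(OCOC)cc(OCOC)c(Br)c1O[C@H](c1ccc2c(c1)CCC(C)(C)O2)CC(=O)N(C)OC | intermediate
17 | lithium alkoxide of (2S)-8-bromo-2-(2,2-dimethylchroman-6-yl)-4-[methoxy(methyl)amino]-5,7-bis(methoxymethoxy)chroman-4-ol (C4 unspecified) | Brc1c(OCOC)cc(OCOC)c2c1O[C@H](c1ccc3c(c1)CCC(C)(C)O3)CC2(O[Li])N(C)OC | intermediate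
18 | (S)-8-bromo-2-(2,2-dimethylchroman-6-yl)-5,7-bis(methoxymethoxy)chroman-4-one | Brc1c(OCOC)cc(OCOC)c2c1O[C@H](c1ccc3c(c1)CCC(C)(C)O3)CC2=O | intermediate
19 | (S)-2-(2,2-dimethylchroman-6-yl)-5,7-bis(methoxymethoxy)-8-(3-methylbut-2-en-1-yl)chroman-4-one | CC(C)=CCc1c(OCOC)cc(OCOC)c2c1O[C@H](c1ccc3c(c1)CCC(C)(C)O3)CC2=O | intermediate
20 | euchrenone a16 | CC(C)=CCc1c(O)cc(O)c2c1O[C@H](c1ccc3c(c1)CCC(C)(C)O3)CC2=O | target

**Step count and risk**

Total steps: 11. Longest linear sequence: 9 steps (steps 3 to 11 from 4-hydroxybenzaldehyde; equally steps 1, 2 and 5 to 11 from 4,6-dibromoresorcinol).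

Steps most likely to fail:

1. Step 9. The risk is that n-BuLi adds to the amide carbonyl or removes an α-hydrogen faster than it exchanges bromine, after which the enolate expels the aryloxide and C2 is lost. The fallback closes ring C with palladium instead of lithium and sets out from ether 11. An intramolecular Mizoroki–Heck reaction (Pd(OAc)2, PPh3, Ag2CO3, MeCN, 80 °C) should insert one of the two equivalent C–Br bonds into the terminal alkene in a 6-exo-trig mode and give (S)-8-bromo-2-(2,2-dimethylchroman-6-yl)-5,7-bis(methoxymethoxy)-4-methylenechroman F1. Lemieux–Johnson cleavage of the exocyclic alkene (OsO4 cat., NaIO4, 2,6-lutidine, dioxane/H2O) then gives ketone 18, where the route is rejoined; steps 6 to 8 are bypassed.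

2. Step 5. The risk is that the alkoxyphosphonium ion ionises at the electron-rich benzylic carbon before the hindered phenoxide attacks, so that inversion is incomplete and some material is lost by elimination to the aryl diene. The fallback secures the stereocentre by classical resolution instead of by stereospecific substitution and sets out from acid 14 of insufficient enantiomeric purity. Salt formation with 1-phenylethylamine (the enantiomer whose salt with the (S)-acid crystallises better) gives 1-phenylethylammonium (S)-3-[2,6-dibromo-3,5-bis(methoxymethoxy)phenoxy]-3-(2,2-dimethylchroman-6-yl)propanoate F2, which is recrystallised to constant rotation. Brief partition between EtOAc and cold 1 M HCl releases enantiopure acid 14, which re-enters the route at step 8.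

3. Step 10. The risk is slow oxidative addition into the C8–Br bond between two oxygen substituents, together with transfer of the prenyl group through its tertiary terminus to give the 1,1-dimethylallyl isomer. The fallback sets out from bromide 18 and separates C–C coupling from the choice of alkene terminus. Stille coupling with allyltributylstannane (Pd(PPh3)4, DMF, 100 °C, or Pd2(dba)3/XPhos) gives (S)-8-allyl-2-(2,2-dimethylchroman-6-yl)-5,7-bis(methoxymethoxy)chroman-4-one F3. Cross-metathesis with excess 2-methyl-2-butene (second-generation Grubbs catalyst, RuCl2(=CHPh)(H2IMes)(PCy3), CH2Cl2, 40 °C) converts allyl into prenyl and gives 19, where the route is rejoined.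

**Further compounds**

F1 | step 9 | (S)-8-bromo-2-(2,2-dimethylchroman-6-yl)-5,7-bis(methoxymethoxy)-4-methylenechroman | Brc1c(OCOC)cc(OCOC)c2c1O[C@H](c1ccc3c(c1)CCC(C)(C)O3)CC2=C
F2 | step 5 | 1-phenylethylammonium (S)-3-[2,6-dibromo-3,5-bis(methoxymethoxy)phenoxy]-3-(2,2-dimethylchroman-6-yl)propanoate (the structure does not show the hand of the amine) | CC([NH3+])c1ccccc1.[O-]C(=O)C[C@H](Oc1c(Br)c(OCOC)cc(OCOC)c1Br)c1ccc2c(c1)CCC(C)(C)O2
F3 | step 10 | (S)-8-allyl-2-(2,2-dimethylchroman-6-yl)-5,7-bis(methoxymethoxy)chroman-4-one | C=CCc1c(OCOC)cc(OCOC)c2c1O[C@H](c1ccc3c(c1)CCC(C)(C)O3)CC2=O
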